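The C4 carbonyl of unit 2 (the luteolin half) lies between C3 and ring A carbon C4a. C4a is one of the two equivalent unsubstituted carbons of the symmetric 2,4,6-trioxygenated aryl ring that unit 1 carries at C3, and it sits next to the oxygen para to the biaryl bond, which becomes O1. The route therefore opens the unit 2 pyranone at C4a–C4 and C4–C3. A three-component carbonylative alkynylation of an aryl iodide delivers C4 (from CO) and C3, C2 and ring B (from the catechol alkyne) in one operation. The precursor is the complete unit 1 flavone, hindered biaryl bond included, with one iodine on that ring and the adjacent ring-closing oxygen masked as an aroyl ester.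

Key step: step 11

Remark: the target has no stereocentre and its hindered biaryl axis is unassigned, so axially chiral intermediates are carried as racemates; 3,5-bis(benzyloxy)phenol and 4-(benzyloxy)benzoyl chloride are taken as commercial.

Step 1
Reactants: 1 3,5-bis(benzyloxy)phenol
Product: 3 2,6-bis(benzyloxy)-4-hydroxybenzaldehyde, via aryliminium chloride 2 (not isolated)
Conditions: POCl3 (1.5 equiv), DMF, MeCN, 0 °C → rt; then H2O, 50 °C
Reagents that add atoms: N,N-dimethylformamide, CN(C)C=O; water, O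
Why: Vilsmeier–Haack formylation of a 3,5-dialkoxyphenol should attack mainly the carbon para to the free hydroxyl, and the chelated ortho-formyl isomer expected as the minor product is far less polar and should be removed by crystallization or chromatography.

Step 2
Reactants: 3 2,6-bis(benzyloxy)-4-hydroxybenzaldehyde
Product: 4 2,6-bis(benzyloxy)-4-(methoxymethoxy)benzaldehyde
Conditions: MOMCl, i-Pr2NEt, CH2Cl2, 0 °C → rt
Reagents that add atoms: chloromethyl methyl ether, COCCl
Why: Base-mediated O-alkylation (acetal ether formation) of the acidic 4-hydroxybenzaldehyde caps the only free hydroxyl, so that the aldehyde is not deactivated as a phenoxide in the next step and the oxygen para to the future biaryl bond stays distinguishable from the two benzylated ones.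

Step 3
Reactants: 4 2,6-bis(benzyloxy)-4-(methoxymethoxy)benzaldehyde
Product: 5 2-[2,6-bis(benzyloxy)-4-(methoxymethoxy)phenyl]acetonitrile
Conditions: TosMIC, t-BuOK, DME, −40 °C → rt; then MeOH, reflux
Reagents that add atoms: p-toluenesulfonylmethyl isocyanide, Cc1ccc(cc1)S(=O)(=O)C[N+]#[C-]
Why: The van Leusen reductive cyanation converts an aromatic aldehyde directly into the homologous arylacetonitrile under basic conditions that benzyl and methoxymethyl ethers tolerate, the isocyanide carbon leaving as methyl formate and the sulfonyl group as sulfinate.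

Step 4
Reactants: 5 2-[2,6-bis(benzyloxy)-4-(methoxymethoxy)phenyl]acetonitrile
Product: 6 2-[2,6-bis(benzyloxy)-4-(methoxymethoxy)phenyl]acetic acid
Conditions: KOH, EtOH–H2O, reflux; then 1 M HCl to pH 4, 0 °C
Reagents that add atoms: potassium hydroxide, [K+].[OH-]; water, O
Why: Alkaline nitrile hydrolysis of the unhindered benzylic nitrile gives the carboxylate without touching the base-stable ethers, and cold acidification to pH 4 should liberate the acid before the acetal ether can cleave.

Step 5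
Reactants: 6 2-[2,6-bis(benzyloxy)-4-(methoxymethoxy)phenyl]acetic acid
Product: 7 2-[2,6-bis(benzyloxy)-4-(methoxymethoxy)phenyl]-N-methoxy-N-methylacetamide
Conditions: MeNH(OMe)·HCl, EDC·HCl, HOBt, i-Pr2NEt, CH2Cl2, rt
Reagents that add atoms: N,O-dimethylhydroxylamine hydrochloride, CNOC.Cl
Why: Carbodiimide-mediated amide coupling through the hydroxybenzotriazole ester gives the Weinreb amide under near-neutral conditions compatible with the acetal ether.

Step 6
Reactants: 8 3,5-dimethoxyphenol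
Product: 9 1,3-dimethoxy-5-(methoxymethoxy)benzene
Conditions: MOMCl, i-Pr2NEt, CH2Cl2, 0 °C → rt
Reagents that add atoms: chloromethyl methyl ether, COCCl
Why: Base-mediated O-alkylation installs the methoxymethyl ether, which protects the phenol and serves as the strongest ortho-directing group on the ring for the metalation that follows.

Step 7
Reactants: 9 1,3-dimethoxy-5-(methoxymethoxy)benzene; 7 2-[2,6-bis(benzyloxy)-4-(methoxymethoxy)phenyl]-N-methoxy-N-methylacetamide
Product: 12 2-[2,6-bis(benzyloxy)-4-hydroxyphenyl]-1-(2-hydroxy-4,6-dimethoxyphenyl)ethan-1-one, via aryllithium 10 (not isolated), via bis(methoxymethyl) ketone 11 (not isolated)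
Conditions: 9 (1.5 equiv), n-BuLi, THF, 0 °C; 7, −78 → 0 °C; then 3 M HCl, MeOH, 50 °C
Reagents that add atoms: none
Why: Directed ortho-metalation should place lithium between the methoxymethoxy and methoxy groups, the aryllithium then acylates the Weinreb amide through a chelated tetrahedral adduct that cannot over-add, and acid-catalysed acetal exchange with methanol finally removes both methoxymethyl groups while the benzyl ethers survive.

Step 8
Reactants: 12 2-[2,6-bis(benzyloxy)-4-hydroxyphenyl]-1-(2-hydroxy-4,6-dimethoxyphenyl)ethan-1-one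
Product: 13 2-[2,6-bis(benzyloxy)-4-hydroxy-3-iodophenyl]-1-(2-hydroxy-4,6-dimethoxyphenyl)ethan-1-one
Conditions: NIS (1.0 equiv), MeCN–CH2Cl2, −40 → 0 °C
Reagents that add atoms: N-iodosuccinimide, O=C1CCC(=O)N1I
Why: Electrophilic aromatic iodination should occur at one of the two equivalent carbons ortho to the hydroxyl of the future ring A of unit 2, a phloroglucinol-type ring far more nucleophilic than the ketone-deactivated, chelated ring A of unit 1, and one equivalent of reagent at low temperature limits double iodination.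

Step 9
Reactants: 13 2-[2,6-bis(benzyloxy)-4-hydroxy-3-iodophenyl]-1-(2-hydroxy-4,6-dimethoxyphenyl)ethan-1-one; 14 4-(benzyloxy)benzoyl chloride
Product: 17 3,5-bis(benzyloxy)-4-{2-[4-(benzyloxy)phenyl]-5,7-dimethoxy-4-oxo-4H-chromen-3-yl}-2-iodophenyl 4-(benzyloxy)benzoate, via bis(aroyl) ester 15 (not isolated), via 1,3-diketone 16 (not isolated)
Conditions: 14 (2.5 equiv), K2CO3, acetone, reflux; then TsOH·H2O (cat.), toluene, 80 °C
Reagents that add atoms: none
Why: After aroylation of both phenols the deoxybenzoin enolate takes the aroyl group from the neighbouring ester (Baker–Venkataraman rearrangement) and the 2-aryl-1,3-diketone cyclodehydrates to the 2,3-diarylchromone, while the second ester stays on the oxygen para to the biaryl bond as the protecting group needed for the key step.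

Step 10
Reactants: 18 3,4-bis(benzyloxy)benzaldehyde
Product: 19 1,2-bis(benzyloxy)-4-ethynylbenzene
Conditions: dimethyl (1-diazo-2-oxopropyl)phosphonate, K2CO3, MeOH–THF, rt
Reagents that add atoms: dimethyl (1-diazo-2-oxopropyl)phosphonate, COP(=O)(OC)C(=[N+]=[N-])C(C)=O
Why: Seyferth–Gilbert homologation with the Ohira–Bestmann reagent converts the non-enolizable aromatic aldehyde into the terminal alkyne in one operation under mild carbonate–methanol conditions.

Step 11
Reactants: 17 3,5-bis(benzyloxy)-4-{2-[4-(benzyloxy)phenyl]-5,7-dimethoxy-4-oxo-4H-chromen-3-yl}-2-iodophenyl 4-(benzyloxy)benzoate; 19 1,2-bis(benzyloxy)-4-ethynylbenzene; 20 carbon monoxide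
Product: 21 3,5-bis(benzyloxy)-4-{2-[4-(benzyloxy)phenyl]-5,7-dimethoxy-4-oxo-4H-chromen-3-yl}-2-{3-[3,4-bis(benzyloxy)phenyl]prop-2-ynoyl}phenyl 4-(benzyloxy)benzoate
Conditions: PdCl2(PPh3)2 (5 mol %), CuI (5 mol %), CO (5 bar), i-Pr2NEt, THF, 40 °C, slow addition of 19
Reagents that add atoms: none
Why: PdCl2(PPh3)2 (divalent palladium) is reduced in the flask to zerovalent palladium, which inserts into the C–I bond of 17; migratory insertion of CO gives the aroylpalladium iodide, the copper acetylide formed from 19, CuI (monovalent copper) and the amine transmetalates, and reductive elimination releases ynone 21 with the new C4a–C4 and C4–C3 bonds of unit 2. The closest known reaction type is the three-component carbonylative Sonogashira coupling of aryl iodides, CO and terminal alkynes, which is established for iodoarenes carrying an ortho acyloxy group. No ring is closed and no stereocentre is created in this step. The selectivity needed is carbonylative over direct alkynylation, and it is secured by the electron-rich, doubly ortho-substituted arylpalladium species (fast CO insertion, slow direct coupling), by CO pressure and by slow addition of the alkyne, which also limits alkyne homocoupling. Premature cyclization is excluded because the only oxygen that could close the ring is an aroyl ester and the base is a hindered tertiary amine that neither cleaves the ester nor adds to the ynone, and the single C–I bond, placed at one of the two formerly equivalent free carbons of the future ring A of unit 2, fixes where C4 is attached.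

Step 12
Reactants: 21 3,5-bis(benzyloxy)-4-{2-[4-(benzyloxy)phenyl]-5,7-dimethoxy-4-oxo-4H-chromen-3-yl}-2-{3-[3,4-bis(benzyloxy)phenyl]prop-2-ynoyl}phenyl 4-(benzyloxy)benzoate
Product: 23 3-{5,7-bis(benzyloxy)-2-[3,4-bis(benzyloxy)phenyl]-4-oxo-4H-chromen-6-yl}-2-[4-(benzyloxy)phenyl]-5,7-dimethoxy-4H-chromen-4-one, via enaminone 22 (not isolated)
Conditions: Et2NH (10 equiv), THF–MeOH, rt; then K2CO3 (0.3 equiv), 50 °C
Reagents that add atoms: none
Why: Conjugate addition of diethylamine turns the ynone into a β-amino enone, so the phenoxide freed by methanolysis of the single aroyl ester can only attack the amine-bearing carbon (6-endo oxa-Michael addition–elimination) and, being the oxygen para to the biaryl bond, gives the 6-linked pyranone of unit 2 rather than an aurone or an 8-linked isomer.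

Step 13
Reactants: 23 3-{5,7-bis(benzyloxy)-2-[3,4-bis(benzyloxy)phenyl]-4-oxo-4H-chromen-6-yl}-2-[4-(benzyloxy)phenyl]-5,7-dimethoxy-4H-chromen-4-one
Product: 24 3-[2-(3,4-dihydroxyphenyl)-5,7-dihydroxy-4-oxo-4H-chromen-6-yl]-5-hydroxy-2-(4-hydroxyphenyl)-7-methoxy-4H-chromen-4-one
Conditions: BCl3 (12 equiv), pentamethylbenzene (15 equiv), CH2Cl2, −78 → 0 °C → rt; then MeOH, H2O
Reagents that add atoms: none
Why: Lewis acid ether cleavage with BCl3 removes the five benzyl ethers at low temperature while pentamethylbenzene traps the benzyl cations, and on warming it cleaves the unit 1 methyl ether at C5 through chelation to the C4 carbonyl, whereas the unchelated methyl ether at C7 should survive.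

Compound list
1 | 3,5-bis(benzyloxy)phenol | Oc1cc(OCc2ccccc2)cc(OCc2ccccc2)c1 | starting material
2 | [2,6-bis(benzyloxy)-4-hydroxyphenyl]methylidene-dimethylammonium chloride | C[N+](C)=Cc1c(OCc2ccccc2)cc(O)cc1OCc1ccccc1.[Cl-] | intermediate (not isolated)
3 | 2,6-bis(benzyloxy)-4-hydroxybenzaldehyde | O=Cc1c(OCc2ccccc2)cc(O)cc1OCc1ccccc1 | intermediate
4 | 2,6-bis(benzyloxy)-4-(methoxymethoxy)benzaldehyde | COCOc1cc(OCc2ccccc2)c(C=O)c(OCc2ccccc2)c1 | intermediate
5 | 2-[2,6-bis(benzyloxy)-4-(methoxymethoxy)phenyl]acetonitrile | COCOc1cc(OCc2ccccc2)c(CC#N)c(OCc2ccccc2)c1 | intermediate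
6 | 2-[2,6-bis(benzyloxy)-4-(methoxymethoxy)phenyl]acetic acid | COCOc1cc(OCc2ccccc2)c(CC(=O)O)c(OCc2ccccc2)c1 | intermediate
7 | 2-[2,6-bis(benzyloxy)-4-(methoxymethoxy)phenyl]-N-methoxy-N-methylacetamide | COCOc1cc(OCc2ccccc2)c(CC(=O)N(C)OC)c(OCc2ccccc2)c1 | intermediate
8 | 3,5-dimethoxyphenol | COc1cc(O)cc(OC)c1 | starting material
9 | 1,3-dimethoxy-5-(methoxymethoxy)benzene | COCOc1cc(OC)cc(OC)c1 | intermediate
10 | [2,4-dimethoxy-6-(methoxymethoxy)phenyl]lithium | [Li]c1c(OC)cc(OC)cc1OCOC | intermediate (not isolated)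
11 | 2-[2,6-bis(benzyloxy)-4-(methoxymethoxy)phenyl]-1-[2,4-dimethoxy-6-(methoxymethoxy)phenyl]ethan-1-one | COCOc1cc(OC)cc(OC)c1C(=O)Cc1c(OCc2ccccc2)cc(OCOC)cc1OCc1ccccc1 | intermediate (not isolated)
12 | 2-[2,6-bis(benzyloxy)-4-hydroxyphenyl]-1-(2-hydroxy-4,6-dimethoxyphenyl)ethan-1-one | COc1cc(O)c(C(=O)Cc2c(OCc3ccccc3)cc(O)cc2OCc2ccccc2)c(OC)c1 | intermediate
13 | 2-[2,6-bis(benzyloxy)-4-hydroxy-3-iodophenyl]-1-(2-hydroxy-4,6-dimethoxyphenyl)ethan-1-one | COc1cc(O)c(C(=O)Cc2c(OCc3ccccc3)cc(O)c(I)c2OCc2ccccc2)c(OC)c1 | intermediate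
14 | 4-(benzyloxy)benzoyl chloride | O=C(Cl)c1ccc(OCc2ccccc2)cc1 | starting material
15 | 3,5-bis(benzyloxy)-4-[2-(2-{[4-(benzyloxy)benzoyl]oxy}-4,6-dimethoxyphenyl)-2-oxoethyl]-2-iodophenyl 4-(benzyloxy)benzoate | COc1cc(OC(=O)c2ccc(OCc3ccccc3)cc2)c(C(=O)Cc2c(OCc3ccccc3)cc(OC(=O)c3ccc(OCc4ccccc4)cc3)c(I)c2OCc2ccccc2)c(OC)c1 | intermediate (not isolated)
16 | 3,5-bis(benzyloxy)-4-{1-[4-(benzyloxy)phenyl]-3-(2-hydroxy-4,6-dimethoxyphenyl)-1,3-dioxopropan-2-yl}-2-iodophenyl 4-(benzyloxy)benzoate (racemic, configurationally labile) | COc1cc(O)c(C(=O)C(C(=O)c2ccc(OCc3ccccc3)cc2)c2c(OCc3ccccc3)cc(OC(=O)c3ccc(OCc4ccccc4)cc3)c(I)c2OCc2ccccc2)c(OC)c1 | intermediate (not isolated)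
17 | 3,5-bis(benzyloxy)-4-{2-[4-(benzyloxy)phenyl]-5,7-dimethoxy-4-oxo-4H-chromen-3-yl}-2-iodophenyl 4-(benzyloxy)benzoate | COc1cc(OC)c2c(=O)c(-c3c(OCc4ccccc4)cc(OC(=O)c4ccc(OCc5ccccc5)cc4)c(I)c3OCc3ccccc3)c(-c3ccc(OCc4ccccc4)cc3)oc2c1 | intermediate
18 | 3,4-bis(benzyloxy)benzaldehyde | O=Cc1ccc(OCc2ccccc2)c(OCc2ccccc2)c1 | starting material
19 | 1,2-bis(benzyloxy)-4-ethynylbenzene | C#Cc1ccc(OCc2ccccc2)c(OCc2ccccc2)c1 | intermediate
20 | carbon monoxide | [C-]#[O+] | starting material
21 | 3,5-bis(benzyloxy)-4-{2-[4-(benzyloxy)phenyl]-5,7-dimethoxy-4-oxo-4H-chromen-3-yl}-2-{3-[3,4-bis(benzyloxy)phenyl]prop-2-ynoyl}phenyl 4-(benzyloxy)benzoate | COc1cc(OC)c2c(=O)c(-c3c(OCc4ccccc4)cc(OC(=O)c4ccc(OCc5ccccc5)cc4)c(C(=O)C#Cc4ccc(OCc5ccccc5)c(OCc5ccccc5)c4)c3OCc3ccccc3)c(-c3ccc(OCc4ccccc4)cc3)oc2c1 | intermediate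
22 | 3,5-bis(benzyloxy)-4-{2-[4-(benzyloxy)phenyl]-5,7-dimethoxy-4-oxo-4H-chromen-3-yl}-2-{(2E)-3-[3,4-bis(benzyloxy)phenyl]-3-(diethylamino)prop-2-enoyl}phenyl 4-(benzyloxy)benzoate | COc1cc(OC)c2c(=O)c(-c3c(OCc4ccccc4)cc(OC(=O)c4ccc(OCc5ccccc5)cc4)c(C(=O)/C=C(/N(CC)CC)c4ccc(OCc5ccccc5)c(OCc5ccccc5)c4)c3OCc3ccccc3)c(-c3ccc(OCc4ccccc4)cc3)oc2c1 | intermediate (not isolated)
23 | 3-{5,7-bis(benzyloxy)-2-[3,4-bis(benzyloxy)phenyl]-4-oxo-4H-chromen-6-yl}-2-[4-(benzyloxy)phenyl]-5,7-dimethoxy-4H-chromen-4-one | COc1cc(OC)c2c(=O)c(-c3c(OCc4ccccc4)cc4oc(-c5ccc(OCc6ccccc6)c(OCc6ccccc6)c5)cc(=O)c4c3OCc3ccccc3)c(-c3ccc(OCc4ccccc4)cc3)oc2c1 | intermediate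
24 | 3-[2-(3,4-dihydroxyphenyl)-5,7-dihydroxy-4-oxo-4H-chromen-6-yl]-5-hydroxy-2-(4-hydroxyphenyl)-7-methoxy-4H-chromen-4-one | COc1cc(O)c2c(=O)c(-c3c(O)cc4oc(-c5ccc(O)c(O)c5)cc(=O)c4c3O)c(-c3ccc(O)cc3)oc2c1 | target

Total step count: 13. Longest linear sequence: 11 steps (steps 1–5, 7–9 and 11–13).

Steps most likely to fail

1. Step 11. The aryl(alkynyl)palladium species may reductively eliminate before CO has inserted (direct alkynylation), oxidative addition at the doubly ortho-substituted C–I bond may be slow, and 19 may be consumed by oxidative dimerization. The fallback sets out from 17 and builds the pyranone by the chalcone route, without CO. Stille coupling of 17 with tributyl(1-ethoxyvinyl)stannane (PdCl2(PPh3)2, toluene, 100 °C) would give the enol ether F1, which dilute HCl in THF would hydrolyse to the aryl methyl ketone F2. K2CO3 in MeOH would remove the aroyl ester to give the 2-hydroxyacetophenone F3. Claisen–Schmidt condensation of F3 with aldehyde 18 (KOH, EtOH–THF, rt) would give the (E)-chalcone F4, whose only free hydroxyl is the one para to the biaryl bond. Oxidative cyclization with catalytic I2 in DMSO at 120 °C would then give 23, where the fallback rejoins the route.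

2. Step 9. Acyl transfer to the crowded enolate carbon may stall at the ester stage, or the congested diketone may undergo retro-Claisen cleavage before it cyclodehydrates. The fallback sets out from 13 and forms the C2–C3 bond by an aldol reaction instead. Condensation of 13 with 4-(benzyloxy)benzaldehyde (O=Cc1ccc(OCc2ccccc2)cc1; piperidine, EtOH, reflux), followed by oxa-Michael closure, would give the racemic trans-2,3-diarylchroman-4-one F5. Acylation of its free phenol with 14 (Et3N, DMAP, CH2Cl2) would give the ester F6. Dehydrogenation with DDQ in dioxane at reflux would give 17, where the fallback rejoins the route.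

3. Step 7. The basic aryllithium may abstract a proton from the benzylic methylene of the amide instead of adding to it. The fallback sets out from nitrile 5 and uses a non-basic organocerium addition to an aldehyde followed by oxidation. Reduction of 5 with i-Bu2AlH (toluene, −78 °C; aqueous acid work-up) would give the arylacetaldehyde F7. Aryllithium 10, made as in step 7, would be transmetalated with anhydrous CeCl3 in THF at −78 °C to the arylcerium dichloride F8. Addition of F8 to F7 would give the racemic carbinol F9, and Dess–Martin periodinane oxidation (CH2Cl2, rt) would give ketone 11. The fallback rejoins the route there, and the acid treatment of step 7 then gives 12.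

Further compounds
F1 | step 11 | 3,5-bis(benzyloxy)-4-{2-[4-(benzyloxy)phenyl]-5,7-dimethoxy-4-oxo-4H-chromen-3-yl}-2-(1-ethoxyethenyl)phenyl 4-(benzyloxy)benzoate | COc1cc(OC)c2c(=O)c(-c3c(OCc4ccccc4)cc(OC(=O)c4ccc(OCc5ccccc5)cc4)c(C(=C)OCC)c3OCc3ccccc3)c(-c3ccc(OCc4ccccc4)cc3)oc2c1
F2 | step 11 | 2-acetyl-3,5-bis(benzyloxy)-4-{2-[4-(benzyloxy)phenyl]-5,7-dimethoxy-4-oxo-4H-chromen-3-yl}phenyl 4-(benzyloxy)benzoate | COc1cc(OC)c2c(=O)c(-c3c(OCc4ccccc4)cc(OC(=O)c4ccc(OCc5ccccc5)cc4)c(C(C)=O)c3OCc3ccccc3)c(-c3ccc(OCc4ccccc4)cc3)oc2c1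
F3 | step 11 | 3-[3-acetyl-2,6-bis(benzyloxy)-4-hydroxyphenyl]-2-[4-(benzyloxy)phenyl]-5,7-dimethoxy-4H-chromen-4-one | COc1cc(OC)c2c(=O)c(-c3c(OCc4ccccc4)cc(O)c(C(C)=O)c3OCc3ccccc3)c(-c3ccc(OCc4ccccc4)cc3)oc2c1
F4 | step 11 | 3-(2,6-bis(benzyloxy)-3-{(2E)-3-[3,4-bis(benzyloxy)phenyl]prop-2-enoyl}-4-hydroxyphenyl)-2-[4-(benzyloxy)phenyl]-5,7-dimethoxy-4H-chromen-4-one | COc1cc(OC)c2c(=O)c(-c3c(OCc4ccccc4)cc(O)c(C(=O)/C=C/c4ccc(OCc5ccccc5)c(OCc5ccccc5)c4)c3OCc3ccccc3)c(-c3ccc(OCc4ccccc4)cc3)oc2c1
F5 | step 9 | trans-2-[4-(benzyloxy)phenyl]-3-[2,6-bis(benzyloxy)-4-hydroxy-3-iodophenyl]-5,7-dimethoxychroman-4-one (racemic; one enantiomer drawn) | COc1cc(OC)c2c(c1)O[C@@H](c1ccc(OCc3ccccc3)cc1)[C@H](c1c(OCc3ccccc3)cc(O)c(I)c1OCc1ccccc1)C2=O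
F6 | step 9 | 3,5-bis(benzyloxy)-4-{trans-2-[4-(benzyloxy)phenyl]-5,7-dimethoxy-4-oxochroman-3-yl}-2-iodophenyl 4-(benzyloxy)benzoate (racemic; one enantiomer drawn) | COc1cc(OC)c2c(c1)O[C@@H](c1ccc(OCc3ccccc3)cc1)[C@H](c1c(OCc3ccccc3)cc(OC(=O)c3ccc(OCc4ccccc4)cc3)c(I)c1OCc1ccccc1)C2=O
F7 | step 7 | 2-[2,6-bis(benzyloxy)-4-(methoxymethoxy)phenyl]acetaldehyde | COCOc1cc(OCc2ccccc2)c(CC=O)c(OCc2ccccc2)c1
F8 | step 7 | dichloro[2,4-dimethoxy-6-(methoxymethoxy)phenyl]cerium | Cl[Ce](Cl)c1c(OC)cc(OC)cc1OCOC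
F9 | step 7 | 2-[2,6-bis(benzyloxy)-4-(methoxymethoxy)phenyl]-1-[2,4-dimethoxy-6-(methoxymethoxy)phenyl]ethan-1-ol (racemic) | COCOc1cc(OC)cc(OC)c1C(O)Cc1c(OCc2ccccc2)cc(OCOC)cc1OCc1ccccc1
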